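The data were computed with made-up constants; noise was put on by code.

The vessel is closed, stirred and isothermal, and Thursday's and Friday's flasks are charged like the summer and noon runs, with substrate and protic impurity the same. But their partner differs.

common to all: substrate 0.13 M

| run | partner | protic impurity | remark | time |
|---|---|---|---|---|
| summer | 0.17 M | 0.13 M | run made earlier |  |
| noon | 0.41 M | 0.13 M | run made earlier |  |
| Thursday's | 0.580 M | 0.130 M |  | 2.5 h |
| Friday's | 0.200 M | 0.130 M |  | 2.5 h |

| run | time / h | intermediate C / % | substrate / % | side product / % | intermediate B / % | target / % |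
|---|---|---|---|---|---|---|
| summer | 0.333 | 2.5 | 70.1 | 4.2 | 11.2 | 0 |
| summer | 0.667 | 6.2 | 52.6 | 6.8 | 18.7 | 0 |
| summer | 1.00 | 11.0 | 41.7 | 7.4 | 23.9 | 0.3 |
| summer | 1.33 | 15.7 | 33.8 | 7.9 | 28.9 | 1.1 |
| summer | 2.00 | 21.8 | 23.7 | 7.5 | 35.1 | 1.7 |
| summer | 2.50 | 25.6 | 18.4 | 6.4 | 38.3 | 2.4 |
| noon | 0.200 | 1.0 | 75.7 | 7.6 | 6.6 | 0 |
| noon | 0.333 | 2.5 | 65.0 | 10.7 | 10.5 | 0.3 |
| noon | 0.500 | 3.7 | 54.7 | 12.6 | 14.1 | 0 |
| noon | 0.667 | 6.3 | 47.0 | 15.3 | 17.3 | 0 |
| noon | 1.00 | 10.5 | 35.9 | 17.5 | 22.3 | 0.5 |
| noon | 1.50 | 15.6 | 27.3 | 17.5 | 27.9 | 0.9 |
| noon | 2.50 | 23.2 | 16.9 | 14.8 | 35.2 | 2.4 |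

(each reading ± 0.3 percentage points)

- a reading of substrate is of its free form alone
- a reading of intermediate C is of its free form alone

* which of these there is most of at the end, counted by the substrate in it, Thursday's (side product / substrate / intermediate C / intermediate B)
* which of these there is most of at the end, counted by the substrate in it, Friday's (side product / substrate / intermediate C / intermediate B)
* final amount of the leader among these, as a percentage of the substrate charged, in Thursday's
* final amount of the leader among these, as a percentage of the substrate charged, in Friday's

So I count partner in equivalents of the substrate charge: 1.31 in summer, 3.15 at noon, 4.46 on Thursday and 1.54 on Friday. Both earlier runs have a reading at the asked time, where intermediate B stands at 38.3 % and 35.2 % of the charge.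

From these I read the partner price, a sensitivity: the fraction of the charge lost from intermediate B at the end per added equivalent of partner, with substrate, protic impurity and time held. It is 1.68 % per equivalent, a reading from two values that each carry 0.3 percentage points.

Carried on from noon, my price gives Thursday's 33.0 %; carried from summer, it gives Friday's 37.9 %. Side product pays the other way, gaining 4.55 % per equivalent. My estimate for it on Thursday is 20.8 %, less than my estimate for intermediate B. Intermediate C reads 23.2 % at noon and 25.6 % in summer, less than intermediate B in the same run, so I keep intermediate B ahead in both flasks.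

The forecast names intermediate B for Thursday's at 33 % and intermediate B for Friday's at 37.9 %, holding that the chain “barely depends on partner”.

Thursday's flask gives intermediate B at 32.6 %, and Friday's gives intermediate B at 38.1 %. At 1.68 % per equivalent, the price misses them by 0.40 points and 0.20 points.

    substrate + partner ⇌ side product (K = 2.00 /M, k = 1.10 /M/h)
    substrate ⇌ intermediate A (K = 0.560, k = 0.620 /h)
    substrate → intermediate B (k = 0.390 /h)
    intermediate A → intermediate C (k = 0.930 /h)
    intermediate B → target (k = 0.0390 /h)
    intermediate C ⇌ intermediate D (K = 1.00, k = 0.0430 /h)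
    partner + protic impurity → quenched reagent (k = 1.80 /M/h)

In Friday's flask, with concentrations as charged, the forward step to side product alone gives substrate a half-life of 3.2 h, and the step to intermediate B gives a shorter one, 1.8 h. At the asked time, Friday's flask holds 38.1 % in intermediate B and 7.91 % in side product.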